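**Plan**

- Retrosynthesis: the six phenols are masked as methoxymethyl (MOM) ethers and the two ethyl groups are traced back to vinyl. The two Cα–C(vinyl) bonds of the side chains are then cut to a stereorandom bis(α-bromopropanoyl) ketone and Cp2Zr(Cl)(CH=CH2).
- Further back, the two C–Br bonds, the two aryl–CH bonds at the bridging methine and the ring C–prenyl bond are cut. This leads to flopropione, prenyl bromide and 6-methylheptanal, the last from 1-bromo-5-methylhexane and DMF.
- Forward order: no ring is formed. Prenyl is attached to flopropione, two such units are joined through the C8 aldehyde, and the dimer is protected, brominated twice, vinylated twice, hydrogenated and deprotected.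
- Enabling feature: the only stereocentres are the C-2 carbons of the two 2-methylbutanoyl chains. Each is an acyclic CH(CH3)(C2H5) carbon bonded to a ketone carbonyl carbon on one of the two hexasubstituted benzene (phloroglucinol) rings, so each can be made from a planar α-keto radical generated at a C–Br carbon.
- Stereochemistry: both (R) centres come from the chiral bis(oxazoline) ligand on nickel in one enantioconvergent operation. Afterwards they meet only neutral hydrogenation and mild acid.

Key step: step 7

Remark: in the (R,R) target the bridging methine carbon carries two identical aryl groups and is not a stereocentre. The prenyl groups are carried through the key step as spectators. The ligand enantiomer that delivers (R) is to be fixed on the first run. Both ligand enantiomers and (R)-2-methylbutanoyl chloride (fallback only) are taken as purchasable.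

**Route**

Step 1
Reactants: 1 flopropione (2',4',6'-trihydroxypropiophenone); 2 prenyl bromide (1-bromo-3-methylbut-2-ene)
Product: 3 1-[2,4,6-trihydroxy-3-(3-methylbut-2-en-1-yl)phenyl]propan-1-one (3-prenylflopropione)
Conditions: KOH (10% aq.), 2 (0.9 equiv), 0 °C → rt; pH 3 work-up
Reagents that add atoms: none
Why: C-allylation of an ambident phenolate; in water the phloroglucinolate of 1 should react at carbon rather than oxygen (C3 and C5 are equivalent), and a deficit of bromide limits double prenylation.

Step 2
Reactants: 4 1-bromo-5-methylhexane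
Product: 7 6-methylheptanal, via (5-methylhexyl)magnesium bromide 5 (not isolated), via bromomagnesium hemiaminal alkoxide 6 (not isolated)
Conditions: Mg, I2 (cat.), THF, reflux; DMF, 0 °C → rt; 1 M aq. HCl, 0 °C
Reagents that add atoms: N,N-dimethylformamide, CN(C)C=O
Why: Bouveault aldehyde synthesis; the primary Grignard reagent adds once to DMF, and the resulting hemiaminal alkoxide releases the aldehyde only on acidic work-up.

Step 3
Reactants: 3 3-prenylflopropione (2.1 equiv); 7 6-methylheptanal
Product: 9 1,1-bis[2,4,6-trihydroxy-3-(3-methylbut-2-en-1-yl)-5-propanoylphenyl]-6-methylheptane, via ortho-quinone methide 8 (not isolated)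
Conditions: pyrrolidine (20 mol %), AcOH (20 mol %), MeOH, rt → 40 °C, N2
Reagents that add atoms: none
Why: Knoevenagel-type condensation of the vinylogous acid 3 with 7 at its only free ring carbon should give ortho-quinone methide 8, which a second molecule of 3 traps by Michael (Friedel–Crafts-type) addition; the single nucleophilic ring position excludes oligomers and the near-neutral catalyst spares the prenyl groups.

Step 4
Reactants: 9 bridged diprenyl bis(propanoyl) hexaphenol
Product: 10 1,1-bis[2,4,6-tris(methoxymethoxy)-3-(3-methylbut-2-en-1-yl)-5-propanoylphenyl]-6-methylheptane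
Conditions: NaH (6.5 equiv), MOMCl (7 equiv), DMF, 0 °C → rt
Reagents that add atoms: chloromethyl methyl ether (MOMCl), COCCl
Why: Williamson-type O-alkylation of the hexaphenoxide by the hard electrophile MOMCl; NaH is needed for the phenols hydrogen-bonded to the ketones, and reaction at oxygen is favoured over dearomatising C-alkylation of the fully substituted rings.

Step 5
Reactants: 10 hexa-MOM bis(propanoyl) dimer
Product: 12 1,1-bis[3-(2-bromopropanoyl)-2,4,6-tris(methoxymethoxy)-5-(3-methylbut-2-en-1-yl)phenyl]-6-methylheptane (all stereoisomers), via bis(trimethylsilyl enol ether) 11 (not isolated)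
Conditions: LiN(SiMe3)2 (2.5 equiv), TMSCl (3 equiv), THF, −78 → 0 °C; volatiles removed; NBS (2.1 equiv), THF, −78 °C
Reagents that add atoms: N-bromosuccinimide, O=C1CCC(=O)N1Br
Why: α-bromination of a ketone through its silyl enol ether; enolisation can occur only at the two propanoyl CH2 groups (no ring hydrogen, no other acidic site), and the electron-rich enol ethers should take up bromine from NBS at −78 °C faster than the trisubstituted prenyl alkenes, the two C–Br centres forming without control as intended.

Step 6
Reactants: 13 Cp2ZrCl2; 14 vinylmagnesium bromide, CH2=CHMgBr (1.0 equiv, THF solution)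
Product: 15 chloro(vinyl)zirconocene, Cp2Zr(Cl)(CH=CH2)
Conditions: THF, −78 → 0 °C; 1,4-dioxane, filtration of the magnesium salts; used as a THF solution
Reagents that add atoms: none
Why: Salt metathesis (transmetallation) of one Zr–Cl bond with the alkenyl Grignard reagent gives the alkenylzirconocene chloride, the reagent class otherwise reached by hydrozirconation; one equivalent at low temperature avoids the unstable divinyl complex, and removal of magnesium halide keeps a racemic background pathway out of step 7.

Step 7
Reactants: 12 hexa-MOM diprenyl bis(2-bromopropanoyl) dimer (all stereoisomers); 15 Cp2Zr(Cl)(CH=CH2) (3 equiv)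
Product: 16 1,1-bis{2,4,6-tris(methoxymethoxy)-3-[(2R)-2-methylbut-3-enoyl]-5-(3-methylbut-2-en-1-yl)phenyl}-6-methylheptane
Conditions: NiCl2(dimethoxyethane) (10 mol %), 2,2'-methylenebis(cis-4,5-diphenyl-4,5-dihydrooxazole) (13 mol %; the enantiomer that delivers (R,R)-16), DME/THF, 10 °C
Reagents that add atoms: none
Why: A monovalent nickel–vinyl complex carrying the bis(oxazoline) abstracts bromine from either C–Br group to give a planar α-keto radical, which erases the configuration of 12; the radical is captured at nickel, reductive elimination from the trivalent alkyl(vinyl)nickel species forms the Cα–C(vinyl) bond, and transmetallation from 15 restores the catalyst. The closest known reaction type is the nickel/bis(oxazoline)-catalysed enantioconvergent cross-coupling of racemic secondary α-bromo aryl ketones with alkenylzirconocene chlorides, here run twice in one molecule. No ring is closed. Each new (R) centre is set by the chiral ligand on nickel alone, the two sites being remote and independent, so every stereoisomer of 12 should converge on (R,R)-16 while a mismatched event ends in the separable (R,S) diastereomers and thereby raises the enantiopurity of 16. The step needs enantiocontrol at both centres, no deprotonation of the labile α-hydrogens, no migration of the new double bond into conjugation and no attack on the prenyl groups; the near-neutral conditions at 10 °C, the six MOM ethers (no acidic OH) and the fact that radical addition to a prenyl alkene would have to close a seven-membered or larger ring should secure this.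

Step 8
Reactants: 16 hexa-MOM diprenyl bis[(R)-2-methylbut-3-enoyl] dimer
Product: 17 1,1-bis{2,4,6-tris(methoxymethoxy)-3-[(2R)-2-methylbutanoyl]-5-(3-methylbut-2-en-1-yl)phenyl}-6-methylheptane
Conditions: H2 (1 atm), RhCl(PPh3)3 (10 mol %), benzene, rt
Reagents that add atoms: none
Why: Homogeneous hydrogenation with RhCl(PPh3)3 reduces monosubstituted alkenes far faster than trisubstituted ones and causes little double-bond migration, so both vinyl groups should become ethyl while the prenyl groups and the α-centres (unchanged in space, still R by the priority rules) are kept.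

Step 9
Reactants: 17 hexa-MOM diprenyl bis[(R)-2-methylbutanoyl] dimer
Product: 18 1,1-bis{2,4,6-trihydroxy-3-[(2R)-2-methylbutanoyl]-5-(3-methylbut-2-en-1-yl)phenyl}-6-methylheptane (CNP0245910.1)
Conditions: HCl (1 M in MeOH), THF, 0 °C → rt
Reagents that add atoms: none
Why: Acid-catalysed transacetalisation of the six aryl MOM ethers to methanol (acetal cleavage) frees the phenols at room temperature, which should be mild enough to avoid chroman formation from the ortho-prenyl phenols and acid-catalysed enolisation at the α-stereocentres.

**Compound list**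

1 | flopropione (2',4',6'-trihydroxypropiophenone) | CCC(=O)c1c(O)cc(O)cc1O | starting material
2 | prenyl bromide (1-bromo-3-methylbut-2-ene) | CC(C)=CCBr | starting material
3 | 1-[2,4,6-trihydroxy-3-(3-methylbut-2-en-1-yl)phenyl]propan-1-one | CCC(=O)c1c(O)cc(O)c(CC=C(C)C)c1O | intermediate
4 | 1-bromo-5-methylhexane | CC(C)CCCCBr | starting material
5 | (5-methylhexyl)magnesium bromide | CC(C)CCCC[Mg]Br | intermediate
6 | bromomagnesium 1-(dimethylamino)-6-methylheptan-1-olate | CC(C)CCCCC(O[Mg]Br)N(C)C | intermediate
7 | 6-methylheptanal | CC(C)CCCCC=O | intermediate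
8 | 3,5-dihydroxy-6-(6-methylheptylidene)-4-(3-methylbut-2-en-1-yl)-2-propanoylcyclohexa-2,4-dien-1-one (ortho-quinone methide, alkene geometry not defined) | CCC(=O)C1=C(O)C(CC=C(C)C)=C(O)C(=CCCCCC(C)C)C1=O | intermediate
9 | 1,1-bis[2,4,6-trihydroxy-3-(3-methylbut-2-en-1-yl)-5-propanoylphenyl]-6-methylheptane | CCC(=O)c1c(O)c(CC=C(C)C)c(O)c(C(CCCCC(C)C)c2c(O)c(CC=C(C)C)c(O)c(C(=O)CC)c2O)c1O | intermediate
10 | 1,1-bis[2,4,6-tris(methoxymethoxy)-3-(3-methylbut-2-en-1-yl)-5-propanoylphenyl]-6-methylheptane | CCC(=O)c1c(OCOC)c(CC=C(C)C)c(OCOC)c(C(CCCCC(C)C)c2c(OCOC)c(CC=C(C)C)c(OCOC)c(C(=O)CC)c2OCOC)c1OCOC | intermediate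
11 | 1,1-bis[2,4,6-tris(methoxymethoxy)-3-(3-methylbut-2-en-1-yl)-5-[1-(trimethylsilyloxy)prop-1-en-1-yl]phenyl]-6-methylheptane (enol ether geometry not defined) | CC=C(O[Si](C)(C)C)c1c(OCOC)c(CC=C(C)C)c(OCOC)c(C(CCCCC(C)C)c2c(OCOC)c(CC=C(C)C)c(OCOC)c(C(=CC)O[Si](C)(C)C)c2OCOC)c1OCOC | intermediate
12 | 1,1-bis[3-(2-bromopropanoyl)-2,4,6-tris(methoxymethoxy)-5-(3-methylbut-2-en-1-yl)phenyl]-6-methylheptane (all stereoisomers) | CC(Br)C(=O)c1c(OCOC)c(CC=C(C)C)c(OCOC)c(C(CCCCC(C)C)c2c(OCOC)c(CC=C(C)C)c(OCOC)c(C(=O)C(C)Br)c2OCOC)c1OCOC | intermediate
13 | Cp2ZrCl2 (zirconocene dichloride) | Cl[Zr](Cl)(C1C=CC=C1)C1C=CC=C1 | starting material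
14 | vinylmagnesium bromide, CH2=CHMgBr | C=C[Mg]Br | starting material
15 | chloro(vinyl)zirconocene, Cp2Zr(Cl)(CH=CH2) | C=C[Zr](Cl)(C1C=CC=C1)C1C=CC=C1 | intermediate
16 | 1,1-bis{2,4,6-tris(methoxymethoxy)-3-[(2R)-2-methylbut-3-enoyl]-5-(3-methylbut-2-en-1-yl)phenyl}-6-methylheptane | C=C[C@@H](C)C(=O)c1c(OCOC)c(CC=C(C)C)c(OCOC)c(C(CCCCC(C)C)c2c(OCOC)c(CC=C(C)C)c(OCOC)c(C(=O)[C@H](C)C=C)c2OCOC)c1OCOC | intermediate
17 | 1,1-bis{2,4,6-tris(methoxymethoxy)-3-[(2R)-2-methylbutanoyl]-5-(3-methylbut-2-en-1-yl)phenyl}-6-methylheptane | CC[C@@H](C)C(=O)c1c(OCOC)c(CC=C(C)C)c(OCOC)c(C(CCCCC(C)C)c2c(OCOC)c(CC=C(C)C)c(OCOC)c(C(=O)[C@H](C)CC)c2OCOC)c1OCOC | intermediate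
18 | 1,1-bis{2,4,6-trihydroxy-3-[(2R)-2-methylbutanoyl]-5-(3-methylbut-2-en-1-yl)phenyl}-6-methylheptane (CNP0245910.1) | CC[C@@H](C)C(=O)c1c(O)c(CC=C(C)C)c(O)c(C(CCCCC(C)C)c2c(O)c(CC=C(C)C)c(O)c(C(=O)[C@H](C)CC)c2O)c1O | target

**Summary**

Total step count: 9. Longest linear sequence: 7 steps (steps 1, 3, 4, 5, 7, 8, 9 from flopropione 1; the same length from bromide 4 through step 2).

Steps most likely to fail:

Step 7. The two ketones are flanked by two ortho acetal groups on fully substituted rings, so bromine abstraction or radical capture at nickel may be slow and the facial selectivity may drop. One side may stay uncoupled. The bromoketone may also cyclise through an ortho acetal oxygen with loss of a MOM group, or the parent vinylzirconium reagent may decay before it transmetallates. The fallback gives up catalyst control for the chiral pool; it sets out from prenyl bromide 2 and aldehyde 7 and comes back at target 18. Commercial phloroglucinol is C-acylated with (R)-2-methylbutanoyl chloride (AlCl3, nitrobenzene, rt; Friedel–Crafts acylation) to give (R)-2-methyl-1-(2,4,6-trihydroxyphenyl)butan-1-one F1. C-prenylation of F1 with 2 under the conditions of step 1 gives (R)-2-methyl-1-[2,4,6-trihydroxy-3-(3-methylbut-2-en-1-yl)phenyl]butan-1-one F2; the phenolate form of the ring should shield the α-hydrogen from base. Condensation of two equivalents of F2 with 7 under the conditions of step 3 gives 18 directly.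

Step 3. The aldehyde may self-condense under amine catalysis. The ortho-quinone methide may tautomerise to a styrene or dimerise before the second arene adds, or the second addition may stall. The fallback separates the two C–C bond formations; it sets out from 3 and 7 and comes back at 9. A three-component Mannich (Betti) reaction of 3 (1 equiv), 7 and morpholine in EtOH at rt should give the isolable Mannich base 1-[2,4,6-trihydroxy-3-[6-methyl-1-(morpholin-4-yl)heptyl]-5-(3-methylbut-2-en-1-yl)phenyl]propan-1-one F3. Heating F3 with a second equivalent of 3 in toluene at 90 °C expels morpholine, so that 8 forms only in the presence of its trap, and Michael addition gives 9.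

Step 9. Cleavage of six hindered acetals may be incomplete at a temperature the molecule tolerates. Longer exposure to acid invites cyclisation of a prenyl group onto a neighbouring phenol and partial epimerisation at the α-centres. The fallback avoids free Brønsted acid; it sets out from 17 and comes back at 18. TMSOTf and 2,2'-bipyridyl in CH2Cl2 at 0 °C (acetal-to-silyl ether exchange of aryl MOM ethers) should give the hexakis(trimethylsilyl) ether 1,1-bis{3-[(2R)-2-methylbutanoyl]-5-(3-methylbut-2-en-1-yl)-2,4,6-tris(trimethylsilyloxy)phenyl}-6-methylheptane F4, which is hydrolysed to 18 with water in THF at rt.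

**Further compounds**

F1 | step 7 | (R)-2-methyl-1-(2,4,6-trihydroxyphenyl)butan-1-one | CC[C@@H](C)C(=O)c1c(O)cc(O)cc1O
F2 | step 7 | (R)-2-methyl-1-[2,4,6-trihydroxy-3-(3-methylbut-2-en-1-yl)phenyl]butan-1-one | CC[C@@H](C)C(=O)c1c(O)cc(O)c(CC=C(C)C)c1O
F3 | step 3 | 1-[2,4,6-trihydroxy-3-[6-methyl-1-(morpholin-4-yl)heptyl]-5-(3-methylbut-2-en-1-yl)phenyl]propan-1-one (racemic) | CCC(=O)c1c(O)c(CC=C(C)C)c(O)c(C(CCCCC(C)C)N2CCOCC2)c1O
F4 | step 9 | 1,1-bis{3-[(2R)-2-methylbutanoyl]-5-(3-methylbut-2-en-1-yl)-2,4,6-tris(trimethylsilyloxy)phenyl}-6-methylheptane | CC[C@@H](C)C(=O)c1c(O[Si](C)(C)C)c(CC=C(C)C)c(O[Si](C)(C)C)c(C(CCCCC(C)C)c2c(O[Si](C)(C)C)c(CC=C(C)C)c(O[Si](C)(C)C)c(C(=O)[C@H](C)CC)c2O[Si](C)(C)C)c1O[Si](C)(C)C
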